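## Retrosynthetic overview
1. The target comes from its nona-silyl ether. The C7–OH is installed last by sterically governed C–H borylation/oxidation of the 7-deoxy 3,5-digallate. Ring A can therefore come from resorcinol, and O5 and O7 never have to be told apart.
2. The 3-O-gallate comes from esterifying the cis-flavan-3-ol, which comes from bulky-hydride reduction of a (2R)-flavan-3-one (sets C3).
3. Key disconnection: ring C of the flavan-3-one comes from a one-carbon ring expansion of a 2-aryl-3-methylene-2,3-dihydrobenzofuran. The ring A ipso carbon shifts from C3 to the exocyclic CH2.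
4. The five-membered ring comes from a 5-exo-dig aryl-radical closure of an (S)-propargyl 2-iodoaryl ether. That ether is made by copper-catalysed enantioselective propargylic etherification (sets C2).
5. Ring B and both galloyl rings come from p-cresol, C3–C4 from HC≡CMgBr, and ring A from resorcinol. Ring order: aromatic rings first, then the five-membered O-ring, then its expansion to ring C.

Assumption: TBS = tert-butyldimethylsilyl (TBSO = its ether); the pybox antipode named in step 8 is assumed to give the (S)-ether, and the mirror-image ligand is used if the sense of induction is opposite.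

## Route

Step 1
Reactants: 1 p-cresol
Product: 4 3,5-dibromo-4-hydroxybenzaldehyde, via 2,6-dibromo-4-methylphenol 2 (not isolated), via 2,6-dibromo-4-(dibromomethyl)phenol 3 (not isolated)
Conditions: Br2 (2.05 equiv), 1,2-dichlorobenzene, 35 °C; Br2 (2.05 equiv), 150 °C; then H2O, 100 °C
Reagents that add atoms: bromine BrBr; water O
Why: Electrophilic aromatic bromination fills both positions ortho to OH, thermal benzylic dibromination then takes the methyl group to the benzal bromide, and hydrolysis gives the aldehyde, a proven one-pot sequence for p-cresol.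

Step 2
Reactants: 4 3,5-dibromo-4-hydroxybenzaldehyde
Product: 5 3,4,5-trihydroxybenzaldehyde
Conditions: degassed 2 M aq NaOH (8 equiv), Cu2O (5 mol %), reflux, N2, 20 h; then 6 M HCl, 0 °C
Reagents that add atoms: sodium hydroxide [Na+].[OH-]
Why: Ullmann-type copper-catalysed hydroxylation of aryl bromides ortho to a phenoxide is the reaction used for 5-bromovanillin, and the para-phenoxide shields the aldehyde from Cannizzaro chemistry.

Step 3
Reactants: 5 3,4,5-trihydroxybenzaldehyde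
Product: 6 3,4,5-tris(TBSO)benzaldehyde
Conditions: TBSCl (3.6 equiv), imidazole (7 equiv), DMF, rt
Reagents that add atoms: tert-butyldimethylsilyl chloride CC(C)(C)[Si](C)(C)Cl
Why: Standard silyl ether protection gives groups with no aromatic C–H bonds, which matters in step 13, and they come off with fluoride without touching aryl esters.

Step 4
Reactants: 6 3,4,5-tris(TBSO)benzaldehyde
Product: 7 3,4,5-tris(TBSO)benzoic acid
Conditions: NaClO2, NaH2PO4, 2-methyl-2-butene, t-BuOH–H2O, rt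
Reagents that add atoms: sodium chlorite [Na+].[O-]Cl=O
Why: The Pinnick oxidation converts aromatic aldehydes to acids at buffered pH without harming aryl silyl ethers.

Step 5
Reactants: 6 3,4,5-tris(TBSO)benzaldehyde; 8 ethynylmagnesium bromide
Product: 10 rac-1-[3,4,5-tris(TBSO)phenyl]prop-2-yn-1-yl acetate, via bromomagnesium alkoxide 9 (not isolated)
Conditions: 8 (1.2 equiv), THF, 0 °C; then Ac2O (1.5 equiv), 0 °C to rt
Reagents that add atoms: acetic anhydride CC(=O)OC(C)=O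
Why: Grignard 1,2-addition followed by in situ O-acetylation gives the propargylic ester in one flask, and the racemate is sufficient because step 8 is enantioconvergent.

Step 6
Reactants: 11 resorcinol
Product: 12 2-iodoresorcinol
Conditions: I2 (1.05 equiv), NaHCO3 (1.1 equiv), H2O, 0 °C to rt
Reagents that add atoms: iodine [I][I]
Why: Electrophilic iodination in aqueous bicarbonate is known to give the 2-iodo isomer between the two OH groups, which marks the future C4a and keeps both oxygens equivalent.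

Step 7
Reactants: 12 2-iodoresorcinol; 7 3,4,5-tris(TBSO)benzoic acid
Product: 13 3-hydroxy-2-iodophenyl 3,4,5-tris(TBSO)benzoate
Conditions: 12 (3 equiv, excess recovered), 7 (1 equiv), EDC·HCl (1.2 equiv), DMAP (0.1 equiv), CH2Cl2–THF, 0 °C to rt
Reagents that add atoms: none
Why: Steglich-type esterification with the cheap symmetrical diol in excess gives mainly the monoester, which installs the final 5-O-gallate, tempers the C-nucleophilicity of ring A for step 8 and masks the phenol for step 10.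

Step 8
Reactants: 13 3-hydroxy-2-iodophenyl 3,4,5-tris(TBSO)benzoate; 10 rac-1-[3,4,5-tris(TBSO)phenyl]prop-2-yn-1-yl acetate
Product: 14 2-iodo-3-{(1S)-1-[3,4,5-tris(TBSO)phenyl]prop-2-yn-1-yloxy}phenyl 3,4,5-tris(TBSO)benzoate
Conditions: CuOTf·0.5C6H6 (5 mol %), (R,R)-Ph-pybox (10 mol %), i-Pr2NEt (1.2 equiv), ClCH2CH2Cl, −10 °C
Reagents that add atoms: none
Why: In this copper-catalysed asymmetric propargylic substitution both enantiomers of 10 funnel into one planar copper allenylidene, which the phenol attacks at the aryl-bearing carbon under ligand control, so the future C2 is set as (S), the same spatial arrangement as 2R in the later rings.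

Step 9
Reactants: 14 2-iodo-3-{(1S)-1-[3,4,5-tris(TBSO)phenyl]prop-2-yn-1-yloxy}phenyl 3,4,5-tris(TBSO)benzoate
Product: 15 (2R)-3-methylidene-2-[3,4,5-tris(TBSO)phenyl]-2,3-dihydro-1-benzofuran-4-yl 3,4,5-tris(TBSO)benzoate
Conditions: (Me3Si)3SiH (1.3 equiv), Et3B (0.2 equiv), trace air, toluene, 0 °C to rt; short plug of Et3N-washed SiO2, used at once
Reagents that add atoms: none
Why: A 5-exo-dig aryl-radical cyclisation in a silane chain closes the five-membered ring exactly at the iodine-marked carbon under neutral, metal-hydride-free conditions, so the exocyclic alkene is not isomerised and C2 is untouched.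

Step 10
Reactants: 15 (2R)-3-methylidene-2-[3,4,5-tris(TBSO)phenyl]-2,3-dihydro-1-benzofuran-4-yl 3,4,5-tris(TBSO)benzoate
Product: 17 (2R)-3-oxo-2-[3,4,5-tris(TBSO)phenyl]-3,4-dihydro-2H-chromen-5-yl 3,4,5-tris(TBSO)benzoate, via hydroxy-iodane adduct 16 (not isolated)
Conditions: PhI(OH)OTs (1.05 equiv), MeCN–H2O 10:1, −20 to 0 °C, 30 min; aq NaHCO3; crude ketone carried straight into step 11
Reagents that add atoms: water O
Why: Proposed new method: the trivalent iodine electrophile adds to the terminal CH2 of the electron-rich styrene-type alkene and water captures the tertiary benzylic cation at C3 to give 16; loss of PhI from the CH2 is then driven by the C3–OH lone pair with a 1,2-shift of the alkoxy-activated ring A ipso carbon, which out-competes the oxygen-bearing, inductively deactivated C2, so the five-membered ring becomes the six-membered 3-ketone while the C2–H stereocentre is never involved; the closest known reaction type is the oxidative semipinacol (Tiffeneau–Demjanov-like) ring expansion of 1-methylene-indanes and -tetralins with the same reagent, not yet shown on a 3-methylene-2,3-dihydrobenzofuran that carries an isomerisation-prone C2 stereocentre.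

Step 11
Reactants: 17 (2R)-3-oxo-2-[3,4,5-tris(TBSO)phenyl]-3,4-dihydro-2H-chromen-5-yl 3,4,5-tris(TBSO)benzoate
Product: 18 (2R,3R)-3-hydroxy-2-[3,4,5-tris(TBSO)phenyl]-3,4-dihydro-2H-chromen-5-yl 3,4,5-tris(TBSO)benzoate
Conditions: LiBH(s-Bu)3 (1.1 equiv), LiBr (2 equiv), THF, −78 °C; AcOH quench at −78 °C
Reagents that add atoms: none
Why: Diastereoselective ketone reduction with the bulky borohydride attacks the half-chair equatorially and gives the axial 3-OH cis to the equatorial 2-aryl group, as established for protected flavan-3-ones, which sets C3 as R; any O5-to-O3 acyl drift is harmless because step 12 acylates whichever OH is free.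

Step 12
Reactants: 18 (2R,3R)-3-hydroxy-2-[3,4,5-tris(TBSO)phenyl]-3,4-dihydro-2H-chromen-5-yl 3,4,5-tris(TBSO)benzoate; 7 3,4,5-tris(TBSO)benzoic acid
Product: 19 (2R,3R)-2-[3,4,5-tris(TBSO)phenyl]-3,4-dihydro-2H-chromene-3,5-diyl bis[3,4,5-tris(TBSO)benzoate]
Conditions: 7 (1.5 equiv), EDC·HCl (2 equiv), DMAP (1 equiv), CH2Cl2, rt
Reagents that add atoms: none
Why: Steglich esterification of the axial 3-OH is the standard way to 3-O-gallates of epi-series flavanols and leaves both stereocentres alone.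

Step 13
Reactants: 19 (2R,3R)-2-[3,4,5-tris(TBSO)phenyl]-3,4-dihydro-2H-chromene-3,5-diyl bis[3,4,5-tris(TBSO)benzoate]
Product: 21 (2R,3R)-7-hydroxy-2-[3,4,5-tris(TBSO)phenyl]-3,4-dihydro-2H-chromene-3,5-diyl bis[3,4,5-tris(TBSO)benzoate], via C7 pinacol boronate 20 (not isolated)
Conditions: [Ir(cod)(OMe)]2 (5 mol %), 4,4'-di-tert-butyl-2,2'-bipyridine (10 mol %), B2pin2 (1.5 equiv), THF, 80 °C; evaporate; 2KHSO5·KHSO4·K2SO4, acetone–H2O, 0 °C, 10 min
Reagents that add atoms: bis(pinacolato)diboron CC1(C)OB(OC1(C)C)B1OC(C)(C)C(C)(C)O1 (boryl group of 20 only); potassium peroxymonosulfate [K+].[O-]S(=O)(=O)OO (the C7 oxygen)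
Why: Iridium-catalysed C–H borylation is sterically controlled and C7–H is the only aromatic C–H in 19 without an ortho substituent (all ring B and galloyl C–H bonds are flanked on both sides, and C6–H and C8–H on one), so the boronate and, after brief near-neutral oxidation, the free phenol appear only at C7 with the esters intact.

Step 14
Reactants: 21 (2R,3R)-7-hydroxy-2-[3,4,5-tris(TBSO)phenyl]-3,4-dihydro-2H-chromene-3,5-diyl bis[3,4,5-tris(TBSO)benzoate]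
Product: 22 epigallocatechin 3,5-digallate
Conditions: Et3N·3HF (30 equiv), THF–MeCN, 0 °C to rt, argon; Sephadex LH-20
Reagents that add atoms: none
Why: Fluoride-driven cleavage of all nine aryl silyl ethers under slightly acidic, non-nucleophilic conditions spares the alkyl and aryl gallate esters, the benzylic C2–O bond and both stereocentres.

## Compound list
1 | p-cresol | Cc1ccc(O)cc1 | starting material
2 | 2,6-dibromo-4-methylphenol | Cc1cc(Br)c(O)c(Br)c1 | intermediate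
3 | 2,6-dibromo-4-(dibromomethyl)phenol | BrC(Br)c1cc(Br)c(O)c(Br)c1 | intermediate
4 | 3,5-dibromo-4-hydroxybenzaldehyde | O=Cc1cc(Br)c(O)c(Br)c1 | intermediate
5 | 3,4,5-trihydroxybenzaldehyde | O=Cc1cc(O)c(O)c(O)c1 | intermediate
6 | 3,4,5-tris(TBSO)benzaldehyde | O=Cc1cc(O[Si](C)(C)C(C)(C)C)c(O[Si](C)(C)C(C)(C)C)c(O[Si](C)(C)C(C)(C)C)c1 | intermediate
7 | 3,4,5-tris(TBSO)benzoic acid | OC(=O)c1cc(O[Si](C)(C)C(C)(C)C)c(O[Si](C)(C)C(C)(C)C)c(O[Si](C)(C)C(C)(C)C)c1 | intermediate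
8 | ethynylmagnesium bromide | C#C[Mg]Br | starting material
9 | bromomagnesium 1-[3,4,5-tris(TBSO)phenyl]prop-2-yn-1-olate | C#CC(O[Mg]Br)c1cc(O[Si](C)(C)C(C)(C)C)c(O[Si](C)(C)C(C)(C)C)c(O[Si](C)(C)C(C)(C)C)c1 | intermediate
10 | rac-1-[3,4,5-tris(TBSO)phenyl]prop-2-yn-1-yl acetate | CC(=O)OC(C#C)c1cc(O[Si](C)(C)C(C)(C)C)c(O[Si](C)(C)C(C)(C)C)c(O[Si](C)(C)C(C)(C)C)c1 | intermediate
11 | resorcinol | Oc1cccc(O)c1 | starting material
12 | 2-iodoresorcinol | Oc1cccc(O)c1I | intermediate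
13 | 3-hydroxy-2-iodophenyl 3,4,5-tris(TBSO)benzoate | O=C(Oc1cccc(O)c1I)c1cc(O[Si](C)(C)C(C)(C)C)c(O[Si](C)(C)C(C)(C)C)c(O[Si](C)(C)C(C)(C)C)c1 | intermediate
14 | 2-iodo-3-{(1S)-1-[3,4,5-tris(TBSO)phenyl]prop-2-yn-1-yloxy}phenyl 3,4,5-tris(TBSO)benzoate | C#C[C@@H](c1cc(O[Si](C)(C)C(C)(C)C)c(O[Si](C)(C)C(C)(C)C)c(O[Si](C)(C)C(C)(C)C)c1)Oc1cccc(OC(=O)c2cc(O[Si](C)(C)C(C)(C)C)c(O[Si](C)(C)C(C)(C)C)c(O[Si](C)(C)C(C)(C)C)c2)c1I | intermediate
15 | (2R)-3-methylidene-2-[3,4,5-tris(TBSO)phenyl]-2,3-dihydro-1-benzofuran-4-yl 3,4,5-tris(TBSO)benzoate | O=C(Oc1cccc2c1C(=C)[C@@H](c1cc(O[Si](C)(C)C(C)(C)C)c(O[Si](C)(C)C(C)(C)C)c(O[Si](C)(C)C(C)(C)C)c1)O2)c1cc(O[Si](C)(C)C(C)(C)C)c(O[Si](C)(C)C(C)(C)C)c(O[Si](C)(C)C(C)(C)C)c1 | intermediate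
16 | {(2R)-3-hydroxy-2-aryl-4-(aroyloxy)-2,3-dihydro-1-benzofuran-3-yl}methyl(phenyl)iodonium tosylate (aryl and aroyl as in 15; C3 configuration not fixed, both epimers converge) | O=C(Oc1cccc2c1C(O)(C[I+]c1ccccc1)[C@@H](c1cc(O[Si](C)(C)C(C)(C)C)c(O[Si](C)(C)C(C)(C)C)c(O[Si](C)(C)C(C)(C)C)c1)O2)c1cc(O[Si](C)(C)C(C)(C)C)c(O[Si](C)(C)C(C)(C)C)c(O[Si](C)(C)C(C)(C)C)c1.Cc1ccc(cc1)S(=O)(=O)[O-] | intermediate
17 | (2R)-3-oxo-2-[3,4,5-tris(TBSO)phenyl]-3,4-dihydro-2H-chromen-5-yl 3,4,5-tris(TBSO)benzoate | O=C(Oc1cccc2c1CC(=O)[C@@H](c1cc(O[Si](C)(C)C(C)(C)C)c(O[Si](C)(C)C(C)(C)C)c(O[Si](C)(C)C(C)(C)C)c1)O2)c1cc(O[Si](C)(C)C(C)(C)C)c(O[Si](C)(C)C(C)(C)C)c(O[Si](C)(C)C(C)(C)C)c1 | intermediate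
18 | (2R,3R)-3-hydroxy-2-[3,4,5-tris(TBSO)phenyl]-3,4-dihydro-2H-chromen-5-yl 3,4,5-tris(TBSO)benzoate | O=C(Oc1cccc2c1C[C@@H](O)[C@@H](c1cc(O[Si](C)(C)C(C)(C)C)c(O[Si](C)(C)C(C)(C)C)c(O[Si](C)(C)C(C)(C)C)c1)O2)c1cc(O[Si](C)(C)C(C)(C)C)c(O[Si](C)(C)C(C)(C)C)c(O[Si](C)(C)C(C)(C)C)c1 | intermediate
19 | (2R,3R)-2-[3,4,5-tris(TBSO)phenyl]-3,4-dihydro-2H-chromene-3,5-diyl bis[3,4,5-tris(TBSO)benzoate] | O=C(Oc1cccc2c1C[C@@H](OC(=O)c1cc(O[Si](C)(C)C(C)(C)C)c(O[Si](C)(C)C(C)(C)C)c(O[Si](C)(C)C(C)(C)C)c1)[C@@H](c1cc(O[Si](C)(C)C(C)(C)C)c(O[Si](C)(C)C(C)(C)C)c(O[Si](C)(C)C(C)(C)C)c1)O2)c1cc(O[Si](C)(C)C(C)(C)C)c(O[Si](C)(C)C(C)(C)C)c(O[Si](C)(C)C(C)(C)C)c1 | intermediate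
20 | 7-(4,4,5,5-tetramethyl-1,3,2-dioxaborolan-2-yl) derivative of 19 | O=C(Oc1cc(B3OC(C)(C)C(C)(C)O3)cc2c1C[C@@H](OC(=O)c1cc(O[Si](C)(C)C(C)(C)C)c(O[Si](C)(C)C(C)(C)C)c(O[Si](C)(C)C(C)(C)C)c1)[C@@H](c1cc(O[Si](C)(C)C(C)(C)C)c(O[Si](C)(C)C(C)(C)C)c(O[Si](C)(C)C(C)(C)C)c1)O2)c1cc(O[Si](C)(C)C(C)(C)C)c(O[Si](C)(C)C(C)(C)C)c(O[Si](C)(C)C(C)(C)C)c1 | intermediate
21 | (2R,3R)-7-hydroxy-2-[3,4,5-tris(TBSO)phenyl]-3,4-dihydro-2H-chromene-3,5-diyl bis[3,4,5-tris(TBSO)benzoate] | O=C(Oc1cc(O)cc2c1C[C@@H](OC(=O)c1cc(O[Si](C)(C)C(C)(C)C)c(O[Si](C)(C)C(C)(C)C)c(O[Si](C)(C)C(C)(C)C)c1)[C@@H](c1cc(O[Si](C)(C)C(C)(C)C)c(O[Si](C)(C)C(C)(C)C)c(O[Si](C)(C)C(C)(C)C)c1)O2)c1cc(O[Si](C)(C)C(C)(C)C)c(O[Si](C)(C)C(C)(C)C)c(O[Si](C)(C)C(C)(C)C)c1 | intermediate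
22 | epigallocatechin 3,5-digallate, (2R,3R) | O=C(Oc1cc(O)cc2c1C[C@@H](OC(=O)c1cc(O)c(O)c(O)c1)[C@@H](c1cc(O)c(O)c(O)c1)O2)c1cc(O)c(O)c(O)c1 | target

## Step count and risk
Total step count: 14. Longest linear sequence: 12 (steps 1–4, then 7–14).

**Step 10 (the proposed new step).** There are three risks:
- Acid released in the reaction could isomerise the labile alkene 15 to the aromatic 3-methylbenzofuran.
- C2 could migrate instead of the aryl carbon, which would give the flavanone.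
- The ketone could lose its C2 configuration.

The fallback uses known chemistry, sets out from 15 and returns at 17. Neutral dihydroxylation (OsO4 cat., NMO, acetone–H2O) from the face opposite the 2-aryl group gives the 3-hydroxy-3-(hydroxymethyl) diol F4. MsCl (1.05 equiv) with 2,4,6-collidine at −20 °C sulfonylates only the primary hydroxyl to give the primary mesylate F5. The classical diol-monosulfonate pinacol-type rearrangement (LiClO4, CaCO3, THF, 50 °C, or Et2AlCl, CH2Cl2, −78 °C) then moves the ring A carbon onto the CH2 and delivers 17 without any oxidant or strong acid.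

**Step 8.** The hindered ortho-iodophenol 13 may react slowly, alkylate at carbon, or give low enantiomeric excess.

The fallback sets out from 6 and 8 and returns at 14. The alkoxide 9 is quenched with aq NH4Cl to the racemic propargylic alcohol F1. MnO2 in CH2Cl2 gives the ynone F2. Oxazaborolidine-catalysed borane reduction ((S)-Me-CBS, BH3·SMe2, THF, −30 °C, aryl as the large group) gives the (R)-propargylic alcohol F3. Mitsunobu etherification with 13 (PPh3, DIAD, toluene, −20 °C) proceeds with inversion to 14.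

**Step 13.** The very crowded 19 may borylate sluggishly, and the aryl ester may suffer in the oxidation.

The fallback moves the C–H oxygenation to the small arene 13 and returns at 22:
- HBpin (1.1 equiv) masks the phenol. The same [Ir(cod)(OMe)]2/bipyridine/B2pin2 system then borylates the only unhindered C–H of this 1,2,3-trisubstituted ring to give the O,C-bis(boryl) ester F6.
- KHSO5 gives the 3,5-dihydroxy-2-iodophenyl ester F7.
- TBSCl (1.0 equiv) with imidazole at −20 °C silylates the unhindered hydroxyl to give the 5-TBSO iodophenol ester F8.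
- F8 is taken through the conditions of steps 8 to 12. This gives in turn the (S)-propargyl ether F9, the 6-TBSO methylene-dihydrobenzofuran F10, its hydroxy-iodane adduct F11, the 7-TBSO flavan-3-one F12, the 7-TBSO cis-alcohol F13 and the deca-silyl digallate F14.
- The conditions of step 14 convert F14 directly into 22.

## Further compounds
F1 | step 8 | rac-1-[3,4,5-tris(TBSO)phenyl]prop-2-yn-1-ol | C#CC(O)c1cc(O[Si](C)(C)C(C)(C)C)c(O[Si](C)(C)C(C)(C)C)c(O[Si](C)(C)C(C)(C)C)c1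
F2 | step 8 | 1-[3,4,5-tris(TBSO)phenyl]prop-2-yn-1-one | C#CC(=O)c1cc(O[Si](C)(C)C(C)(C)C)c(O[Si](C)(C)C(C)(C)C)c(O[Si](C)(C)C(C)(C)C)c1
F3 | step 8 | (1R)-1-[3,4,5-tris(TBSO)phenyl]prop-2-yn-1-ol | C#C[C@H](c1cc(O[Si](C)(C)C(C)(C)C)c(O[Si](C)(C)C(C)(C)C)c(O[Si](C)(C)C(C)(C)C)c1)O
F4 | step 10 | (2R)-3-hydroxy-3-(hydroxymethyl)-2-[3,4,5-tris(TBSO)phenyl]-2,3-dihydro-1-benzofuran-4-yl 3,4,5-tris(TBSO)benzoate, 3-OH anti to the 2-aryl group | O=C(Oc1cccc2c1[C@@](O)(CO)[C@@H](c1cc(O[Si](C)(C)C(C)(C)C)c(O[Si](C)(C)C(C)(C)C)c(O[Si](C)(C)C(C)(C)C)c1)O2)c1cc(O[Si](C)(C)C(C)(C)C)c(O[Si](C)(C)C(C)(C)C)c(O[Si](C)(C)C(C)(C)C)c1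
F5 | step 10 | primary methanesulfonate of F4 | O=C(Oc1cccc2c1[C@@](O)(COS(C)(=O)=O)[C@@H](c1cc(O[Si](C)(C)C(C)(C)C)c(O[Si](C)(C)C(C)(C)C)c(O[Si](C)(C)C(C)(C)C)c1)O2)c1cc(O[Si](C)(C)C(C)(C)C)c(O[Si](C)(C)C(C)(C)C)c(O[Si](C)(C)C(C)(C)C)c1
F6 | step 13 | 2-iodo-3-(pinacolatoboryloxy)-5-(pinacolatoboryl)phenyl 3,4,5-tris(TBSO)benzoate | O=C(Oc1cc(B2OC(C)(C)C(C)(C)O2)cc(OB2OC(C)(C)C(C)(C)O2)c1I)c1cc(O[Si](C)(C)C(C)(C)C)c(O[Si](C)(C)C(C)(C)C)c(O[Si](C)(C)C(C)(C)C)c1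
F7 | step 13 | 3,5-dihydroxy-2-iodophenyl 3,4,5-tris(TBSO)benzoate | O=C(Oc1cc(O)cc(O)c1I)c1cc(O[Si](C)(C)C(C)(C)C)c(O[Si](C)(C)C(C)(C)C)c(O[Si](C)(C)C(C)(C)C)c1
F8 | step 13 | 3-hydroxy-2-iodo-5-(TBSO)phenyl 3,4,5-tris(TBSO)benzoate | O=C(Oc1cc(O[Si](C)(C)C(C)(C)C)cc(O)c1I)c1cc(O[Si](C)(C)C(C)(C)C)c(O[Si](C)(C)C(C)(C)C)c(O[Si](C)(C)C(C)(C)C)c1
F9 | step 13 | 2-iodo-5-(TBSO)-3-{(1S)-1-[3,4,5-tris(TBSO)phenyl]prop-2-yn-1-yloxy}phenyl 3,4,5-tris(TBSO)benzoate | C#C[C@@H](c1cc(O[Si](C)(C)C(C)(C)C)c(O[Si](C)(C)C(C)(C)C)c(O[Si](C)(C)C(C)(C)C)c1)Oc1cc(O[Si](C)(C)C(C)(C)C)cc(OC(=O)c2cc(O[Si](C)(C)C(C)(C)C)c(O[Si](C)(C)C(C)(C)C)c(O[Si](C)(C)C(C)(C)C)c2)c1I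
F10 | step 13 | (2R)-3-methylidene-6-(TBSO)-2-[3,4,5-tris(TBSO)phenyl]-2,3-dihydro-1-benzofuran-4-yl 3,4,5-tris(TBSO)benzoate | O=C(Oc1cc(O[Si](C)(C)C(C)(C)C)cc2c1C(=C)[C@@H](c1cc(O[Si](C)(C)C(C)(C)C)c(O[Si](C)(C)C(C)(C)C)c(O[Si](C)(C)C(C)(C)C)c1)O2)c1cc(O[Si](C)(C)C(C)(C)C)c(O[Si](C)(C)C(C)(C)C)c(O[Si](C)(C)C(C)(C)C)c1
F11 | step 13 | 6-TBSO analogue of iodonium tosylate 16 (C3 configuration not fixed) | O=C(Oc1cc(O[Si](C)(C)C(C)(C)C)cc2c1C(O)(C[I+]c1ccccc1)[C@@H](c1cc(O[Si](C)(C)C(C)(C)C)c(O[Si](C)(C)C(C)(C)C)c(O[Si](C)(C)C(C)(C)C)c1)O2)c1cc(O[Si](C)(C)C(C)(C)C)c(O[Si](C)(C)C(C)(C)C)c(O[Si](C)(C)C(C)(C)C)c1.Cc1ccc(cc1)S(=O)(=O)[O-]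
F12 | step 13 | (2R)-3-oxo-7-(TBSO)-2-[3,4,5-tris(TBSO)phenyl]-3,4-dihydro-2H-chromen-5-yl 3,4,5-tris(TBSO)benzoate | O=C(Oc1cc(O[Si](C)(C)C(C)(C)C)cc2c1CC(=O)[C@@H](c1cc(O[Si](C)(C)C(C)(C)C)c(O[Si](C)(C)C(C)(C)C)c(O[Si](C)(C)C(C)(C)C)c1)O2)c1cc(O[Si](C)(C)C(C)(C)C)c(O[Si](C)(C)C(C)(C)C)c(O[Si](C)(C)C(C)(C)C)c1
F13 | step 13 | (2R,3R)-3-hydroxy-7-(TBSO)-2-[3,4,5-tris(TBSO)phenyl]-3,4-dihydro-2H-chromen-5-yl 3,4,5-tris(TBSO)benzoate | O=C(Oc1cc(O[Si](C)(C)C(C)(C)C)cc2c1C[C@@H](O)[C@@H](c1cc(O[Si](C)(C)C(C)(C)C)c(O[Si](C)(C)C(C)(C)C)c(O[Si](C)(C)C(C)(C)C)c1)O2)c1cc(O[Si](C)(C)C(C)(C)C)c(O[Si](C)(C)C(C)(C)C)c(O[Si](C)(C)C(C)(C)C)c1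
F14 | step 13 | (2R,3R)-7-(TBSO)-2-[3,4,5-tris(TBSO)phenyl]-3,4-dihydro-2H-chromene-3,5-diyl bis[3,4,5-tris(TBSO)benzoate] | O=C(Oc1cc(O[Si](C)(C)C(C)(C)C)cc2c1C[C@@H](OC(=O)c1cc(O[Si](C)(C)C(C)(C)C)c(O[Si](C)(C)C(C)(C)C)c(O[Si](C)(C)C(C)(C)C)c1)[C@@H](c1cc(O[Si](C)(C)C(C)(C)C)c(O[Si](C)(C)C(C)(C)C)c(O[Si](C)(C)C(C)(C)C)c1)O2)c1cc(O[Si](C)(C)C(C)(C)C)c(O[Si](C)(C)C(C)(C)C)c(O[Si](C)(C)C(C)(C)C)c1
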